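**Retrosynthetic overview**
- Target 22 ← O-desilylation ← para-Claisen shift of allyl from the C4' oxygen to C1' ← O-allylation of phenol 15 ← oxidation of the C4'–B bond of aryl boronate 13.
- Feature used: on ring A the carbons C3' (OCH3), C4' (OH) and C5' (bonded to C8) are contiguous, so C3' can be the methoxy-bearing terminus (C3) of a 2-pyrone diene and C4'/C5' the boron-bearing and alkyl-bearing carbons of one alkyne.
- Key disconnection: C3'–C4' and C5'–C6' by Diels–Alder addition of 3-methoxy-2-pyrone 11 to alkynyl boronate 9, then loss of CO2; ring A is the only ring formed (ring B is bought as 3,4-dimethoxybenzaldehyde).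
- 9 ← C-borylation ← O-silylation ← anti-selective addition of the allenylzinc from (R)-but-3-yn-2-yl mesylate to 3,4-dimethoxybenzaldehyde, which sets C7 and C8 before ring A is built.

Key step: step 6

Remark: by CIP analysis the SMILES is (7S,8S), the anti isomer (C7–OH and C8–CH3 on opposite sides when the two aryl groups end the zigzag chain). Neolignan numbering is used: C7 carbinol carbon, C8 methyl-bearing carbon, primed numbers on ring A. 3-Hydroxy-2-pyrone is taken as purchasable.

Step 1
Reactants: 1 (R)-but-3-yn-2-ol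
Product: 2 (R)-but-3-yn-2-yl methanesulfonate
Conditions: MsCl, Et3N, CH2Cl2, −78 → 0 °C
Reagents that add atoms: methanesulfonyl chloride, CS(=O)(=O)Cl
Why: Sulfonylation takes place at oxygen and leaves the C–O bond intact, so the R configuration is kept.

Step 2
Reactants: 2 (R)-but-3-yn-2-yl methanesulfonate; 3 3,4-dimethoxybenzaldehyde
Product: 5 (1S,2S)-1-(3,4-dimethoxyphenyl)-2-methylbut-3-yn-1-ol, via (P)-allenyl(ethyl)zinc 4 (not isolated)
Conditions: Pd(OAc)2 (5 mol %), PPh3 (5 mol %), Et2Zn (3 equiv), THF, −78 → −20 °C; aq NH4Cl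
Reagents that add atoms: diethylzinc, CC[Zn]CC (zinc and one ethyl group, held in 4 only; nothing in 5)
Why: In this known palladium-catalysed zincation–propargylation of propargylic mesylates, zerovalent palladium (from Pd(OAc)2 and Et2Zn) displaces the mesylate anti (SN2'), zinc replaces palladium with retention and allenylzinc 4 adds to the aldehyde by a syn SE2' six-membered cyclic transition state, so C8 is set S by net inversion at the mesylate carbon and C7 is set S because the aryl group sits away from the allenyl methyl (anti adduct).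

Step 3
Reactants: 5 (1S,2S)-1-(3,4-dimethoxyphenyl)-2-methylbut-3-yn-1-ol
Product: 6 tert-butyl{[(1S,2S)-1-(3,4-dimethoxyphenyl)-2-methylbut-3-yn-1-yl]oxy}dimethylsilane
Conditions: TBSOTf, 2,6-lutidine, CH2Cl2, −78 → 0 °C
Reagents that add atoms: tert-butyldimethylsilyl trifluoromethanesulfonate, CC(C)(C)[Si](C)(C)OS(=O)(=O)C(F)(F)F
Why: Silylation of a hindered secondary alcohol with a silyl triflate and a hindered base is standard and touches no stereocentre; the ether later blocks retro-ene cleavage and ionisation at C7 in the hot steps.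

Step 4
Reactants: 6 tert-butyl{[(1S,2S)-1-(3,4-dimethoxyphenyl)-2-methylbut-3-yn-1-yl]oxy}dimethylsilane
Product: 9 2-[(3S,4S)-4-(tert-butyldimethylsilyloxy)-4-(3,4-dimethoxyphenyl)-3-methylbut-1-yn-1-yl]-4,4,5,5-tetramethyl-1,3,2-dioxaborolane, via lithium acetylide 7 (not isolated), via lithium isopropoxy borate 8 (not isolated)
Conditions: n-BuLi, THF, −78 °C; i-PrOBpin, −78 °C; HCl in Et2O, −78 °C → rt
Reagents that add atoms: n-butyllithium, CCCC[Li] (lithium, held in 7 and 8 only); 2-isopropoxy-4,4,5,5-tetramethyl-1,3,2-dioxaborolane, CC(C)OB1OC(C)(C)C(C)(C)O1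
Why: Deprotonation of the terminal alkyne, capture of the acetylide by the isopropoxy boronate and protonolysis of the ate complex with anhydrous HCl is the standard route to alkynyl pinacol boronates, and the base is consumed by the sp C–H before it can reach C8–H.

Step 5
Reactants: 10 3-hydroxy-2H-pyran-2-one
Product: 11 3-methoxy-2H-pyran-2-one
Conditions: MeI, K2CO3, acetone, rt
Reagents that add atoms: iodomethane, CI
Why: Williamson-type O-methylation of the acidic enol OH under mild carbonate conditions that do not open the lactone.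

Step 6
Reactants: 9 2-[(3S,4S)-4-(tert-butyldimethylsilyloxy)-4-(3,4-dimethoxyphenyl)-3-methylbut-1-yn-1-yl]-4,4,5,5-tetramethyl-1,3,2-dioxaborolane; 11 3-methoxy-2H-pyran-2-one
Product: 13 tert-butyl{(1S,2S)-1-(3,4-dimethoxyphenyl)-2-[3-methoxy-2-(4,4,5,5-tetramethyl-1,3,2-dioxaborolan-2-yl)phenyl]propoxy}dimethylsilane, via bridged lactone 12 (not isolated)
Conditions: 11 (3 equiv), mesitylene, 180 °C, sealed tube, argon
Reagents that add atoms: none
Why: The pyrone acts as the diene through C3–C6 and the alkynyl boronate as the dienophile in a thermal Diels–Alder reaction that gives bridged lactone 12, and 12 loses CO2 in a retro-Diels–Alder step driven by aromatisation. The closest known reaction type is the thermal cycloaddition of 2-pyrones with alkynyl pinacol boronates to give aryl pinacol boronates. Ring A is closed by this intermolecular [4+2] cycloaddition, which forms C3'–C4' (pyrone C3 to the boron-bearing carbon) and C5'–C6' (the C8-bearing carbon to pyrone C6). No stereocentre is created, since the two bridgehead centres of 12 vanish with CO2, and C7 and C8 are spectators because the medium holds neither acid nor base and the silyl ether blocks retro-ene cleavage of the C7–C8 bond. The step needs the orientation with boron next to methoxy, and two features point that way: the boron-bearing carbon is the acceptor-substituted alkyne carbon and pairs with the donor-substituted diene terminus C3 (the orientation acrylates take with 3-substituted 2-pyrones), and the branched C8 group, the larger alkyne substituent, is kept at the unsubstituted C6–H terminus. For a 3-alkoxy-2-pyrone this orientation is a prediction and the main risk of the route, to be checked on 13 by NOE (C8–H to H6', OCH3 to H2').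

Step 7
Reactants: 13 tert-butyl{(1S,2S)-1-(3,4-dimethoxyphenyl)-2-[3-methoxy-2-(4,4,5,5-tetramethyl-1,3,2-dioxaborolan-2-yl)phenyl]propoxy}dimethylsilane
Product: 15 2-[(1S,2S)-1-(tert-butyldimethylsilyloxy)-1-(3,4-dimethoxyphenyl)propan-2-yl]-6-methoxyphenol, via aryl borate 14 (not isolated)
Conditions: 30% aq H2O2, aq NaOH, THF, 0 °C → rt; aq NH4Cl
Reagents that add atoms: hydrogen peroxide, OO
Why: Standard oxidation of an aryl boronate, in which hydroperoxide adds to boron, the aryl group shifts from boron to oxygen at the same ring carbon and borate 14 hydrolyses; the silyl group stays on the C7 oxygen because the phenoxide is the more stable oxyanion.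

Step 8
Reactants: 15 2-[(1S,2S)-1-(tert-butyldimethylsilyloxy)-1-(3,4-dimethoxyphenyl)propan-2-yl]-6-methoxyphenol; 16 allyl bromide
Product: 17 {(1S,2S)-2-[2-(allyloxy)-3-methoxyphenyl]-1-(3,4-dimethoxyphenyl)propoxy}(tert-butyl)dimethylsilane
Conditions: K2CO3, DMF, rt → 40 °C
Reagents that add atoms: none
Why: Williamson O-allylation of the hindered phenoxide, with the alkyl silyl ether inert to carbonate.

Step 9
Reactants: 17 {(1S,2S)-2-[2-(allyloxy)-3-methoxyphenyl]-1-(3,4-dimethoxyphenyl)propoxy}(tert-butyl)dimethylsilane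
Product: 21 4-allyl-2-[(1S,2S)-1-(tert-butyldimethylsilyloxy)-1-(3,4-dimethoxyphenyl)propan-2-yl]-6-methoxyphenol, via C3'-allyl ortho-dienone 18 (not isolated), via C5'-allyl ortho-dienone 19 (not isolated), via para-dienone 20 (not isolated)
Conditions: N,N-diethylaniline, 195 °C, sealed tube, argon
Reagents that add atoms: none
Why: Aromatic para-Claisen rearrangement: both ortho carbons (C3', C5') are blocked, so the first [3,3] shift gives dienone 18 or 19, a Cope [3,3] shift carries the allyl group on to C1' (20) and tautomerisation gives the para-allyl phenol, while the neutral amine solvent suppresses ionisation at C7.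

Step 10
Reactants: 21 4-allyl-2-[(1S,2S)-1-(tert-butyldimethylsilyloxy)-1-(3,4-dimethoxyphenyl)propan-2-yl]-6-methoxyphenol
Product: 22 (1S,2S)-2-(5-allyl-2-hydroxy-3-methoxyphenyl)-1-(3,4-dimethoxyphenyl)propan-1-ol
Conditions: TBAF, THF, rt → 40 °C; aq NH4Cl
Reagents that add atoms: none
Why: Fluoride cleaves the Si–O bond under non-acidic conditions, which avoids acid-induced closure of the C4' phenol onto benzylic C7 (dihydrobenzofuran) and leaves both stereocentres untouched.

**Compound list**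
1 | (R)-but-3-yn-2-ol | C#C[C@@H](C)O | starting material
2 | (R)-but-3-yn-2-yl methanesulfonate | C#C[C@@H](C)OS(C)(=O)=O | intermediate
3 | 3,4-dimethoxybenzaldehyde | COc1ccc(C=O)cc1OC | starting material
4 | ethyl[(P)-buta-1,2-dien-1-yl]zinc (not isolated) | CC([H])=[C@@]=C([H])[Zn]CC | intermediate
5 | (1S,2S)-1-(3,4-dimethoxyphenyl)-2-methylbut-3-yn-1-ol | C#C[C@H](C)[C@H](O)c1ccc(OC)c(OC)c1 | intermediate
6 | tert-butyl{[(1S,2S)-1-(3,4-dimethoxyphenyl)-2-methylbut-3-yn-1-yl]oxy}dimethylsilane | C#C[C@H](C)[C@H](O[Si](C)(C)C(C)(C)C)c1ccc(OC)c(OC)c1 | intermediate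
7 | lithium acetylide of 6 (not isolated) | [Li]C#C[C@H](C)[C@H](O[Si](C)(C)C(C)(C)C)c1ccc(OC)c(OC)c1 | intermediate
8 | lithium alkynyl(isopropoxy)pinacolborate (not isolated) | [Li+].CC(C)O[B-]1(C#C[C@H](C)[C@H](O[Si](C)(C)C(C)(C)C)c2ccc(OC)c(OC)c2)OC(C)(C)C(C)(C)O1 | intermediate
9 | 2-[(3S,4S)-4-(tert-butyldimethylsilyloxy)-4-(3,4-dimethoxyphenyl)-3-methylbut-1-yn-1-yl]-4,4,5,5-tetramethyl-1,3,2-dioxaborolane | CC1(C)OB(C#C[C@H](C)[C@H](O[Si](C)(C)C(C)(C)C)c2ccc(OC)c(OC)c2)OC1(C)C | intermediate
10 | 3-hydroxy-2H-pyran-2-one | OC1=CC=COC1=O | starting material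
11 | 3-methoxy-2H-pyran-2-one | COC1=CC=COC1=O | intermediate
12 | 4-methoxy-7-[(1S,2S)-1-(tert-butyldimethylsilyloxy)-1-(3,4-dimethoxyphenyl)propan-2-yl]-8-(pinacolboryl)-2-oxabicyclo[2.2.2]octa-5,7-dien-3-one (not isolated; both bridgehead diastereomers, bridgeheads undefined) | COC12C=CC(OC1=O)C([C@H](C)[C@H](O[Si](C)(C)C(C)(C)C)c1ccc(OC)c(OC)c1)=C2B1OC(C)(C)C(C)(C)O1 | intermediate
13 | tert-butyl{(1S,2S)-1-(3,4-dimethoxyphenyl)-2-[3-methoxy-2-(4,4,5,5-tetramethyl-1,3,2-dioxaborolan-2-yl)phenyl]propoxy}dimethylsilane | COc1cccc([C@H](C)[C@H](O[Si](C)(C)C(C)(C)C)c2ccc(OC)c(OC)c2)c1B1OC(C)(C)C(C)(C)O1 | intermediate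
14 | aryl pinacol borate of 15 (not isolated) | COc1cccc([C@H](C)[C@H](O[Si](C)(C)C(C)(C)C)c2ccc(OC)c(OC)c2)c1OB1OC(C)(C)C(C)(C)O1 | intermediate
15 | 2-[(1S,2S)-1-(tert-butyldimethylsilyloxy)-1-(3,4-dimethoxyphenyl)propan-2-yl]-6-methoxyphenol | COc1cccc([C@H](C)[C@H](O[Si](C)(C)C(C)(C)C)c2ccc(OC)c(OC)c2)c1O | intermediate
16 | allyl bromide | C=CCBr | starting material
17 | {(1S,2S)-2-[2-(allyloxy)-3-methoxyphenyl]-1-(3,4-dimethoxyphenyl)propoxy}(tert-butyl)dimethylsilane | C=CCOc1c(OC)cccc1[C@H](C)[C@H](O[Si](C)(C)C(C)(C)C)c1ccc(OC)c(OC)c1 | intermediate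
18 | 6-allyl-6-methoxy-2-[(1S,2S)-1-(tert-butyldimethylsilyloxy)-1-(3,4-dimethoxyphenyl)propan-2-yl]cyclohexa-2,4-dien-1-one (not isolated; C6 undefined) | C=CCC1(OC)C=CC=C([C@H](C)[C@H](O[Si](C)(C)C(C)(C)C)c2ccc(OC)c(OC)c2)C1=O | intermediate
19 | 6-allyl-2-methoxy-6-[(1S,2S)-1-(tert-butyldimethylsilyloxy)-1-(3,4-dimethoxyphenyl)propan-2-yl]cyclohexa-2,4-dien-1-one (not isolated; C6 undefined) | C=CCC1([C@H](C)[C@H](O[Si](C)(C)C(C)(C)C)c2ccc(OC)c(OC)c2)C=CC=C(OC)C1=O | intermediate
20 | 4-allyl-2-methoxy-6-[(1S,2S)-1-(tert-butyldimethylsilyloxy)-1-(3,4-dimethoxyphenyl)propan-2-yl]cyclohexa-2,5-dien-1-one (not isolated; C4 undefined) | C=CCC1C=C(OC)C(=O)C([C@H](C)[C@H](O[Si](C)(C)C(C)(C)C)c2ccc(OC)c(OC)c2)=C1 | intermediate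
21 | 4-allyl-2-[(1S,2S)-1-(tert-butyldimethylsilyloxy)-1-(3,4-dimethoxyphenyl)propan-2-yl]-6-methoxyphenol | C=CCc1cc(OC)c(O)c([C@H](C)[C@H](O[Si](C)(C)C(C)(C)C)c2ccc(OC)c(OC)c2)c1 | intermediate
22 | (1S,2S)-2-(5-allyl-2-hydroxy-3-methoxyphenyl)-1-(3,4-dimethoxyphenyl)propan-1-ol | C=CCc1cc(OC)c(O)c([C@H](C)[C@H](O)c2ccc(OC)c(OC)c2)c1 | target

Total step count: 10. Longest linear sequence: 9 steps (steps 1–4 and 6–10, from (R)-but-3-yn-2-ol); step 5 is a one-step branch.

**Steps most likely to fail**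

Step 6. The alkyne may add in the reverse orientation (C8 group next to methoxy), or the hindered internal alkyne may react so slowly that the partners decompose at 180 °C. The fallback sets out from 6 and comes back at 15; it gives the alkyne a true acceptor and uses an electron-rich diene whose ortho orientation with alkynoates is documented. Lithiation of 6 (n-BuLi, THF, −78 °C) and quench with methyl chloroformate gives methyl (4S,5S)-5-(tert-butyldimethylsilyloxy)-5-(3,4-dimethoxyphenyl)-4-methylpent-2-ynoate F1. Heating F1 with purchased 1-methoxycyclohexa-1,3-diene (excess, xylene, 160–180 °C, sealed tube; Alder–Rickert reaction) gives the bicyclo[2.2.2]octa-2,5-diene adduct F2, which loses ethene in the same flask to leave methyl 2-[(1S,2S)-1-(tert-butyldimethylsilyloxy)-1-(3,4-dimethoxyphenyl)propan-2-yl]-6-methoxybenzoate F3, with the ester between methoxy and the side chain. LiAlH4 (THF, 0 °C) gives the benzylic alcohol F4 and MnO2 (CH2Cl2) the benzaldehyde F5. mCPBA (CH2Cl2, NaHCO3, 0 °C; Dakin-type Baeyer–Villiger shift of the electron-rich aryl group) gives the aryl formate F6, and K2CO3 in MeOH frees phenol 15.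

Step 2. With an electron-rich aromatic aldehyde the anti/syn preference of the cyclic transition state may be low, or the allenylzinc may lose configuration before it adds. The fallback sets out from 3 and comes back at 6; it uses crotylboration and then exchanges vinyl for ethynyl. Aldehyde 3 is treated at −78 °C (THF/Et2O) with (E)-crotylbis(isopinocampheyl)borane F7, made from trans-but-2-ene, n-BuLi/KOt-Bu, (−)-Ipc2BOMe of the (+)-α-pinene series and BF3·OEt2. This antipode adds to the Si face of aryl aldehydes (antipode assignment from memory, to be confirmed before use), and the (E)-crotyl group gives the anti adduct through a chair transition state. Oxidative work-up (NaOH, H2O2) gives (1S,2S)-1-(3,4-dimethoxyphenyl)-2-methylbut-3-en-1-ol F8, and TBSOTf/2,6-lutidine gives its silyl ether F9. Lemieux–Johnson cleavage (OsO4 catalytic, NaIO4, 2,6-lutidine, dioxane–water; ozone is avoided because of the dimethoxyarene) gives (2R,3S)-3-(tert-butyldimethylsilyloxy)-3-(3,4-dimethoxyphenyl)-2-methylpropanal F10. The Ohira–Bestmann reagent (dimethyl (1-diazo-2-oxopropyl)phosphonate, K2CO3, MeOH, 0 °C) then converts the formyl group into the ethynyl group of 6.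

Step 9. At about 195 °C the benzylic silyl ether may ionise or eliminate, or the ortho-dienones may be diverted into intramolecular Diels–Alder products before the para shift. The fallback sets out from 15 and comes back at 21, so steps 8 and 9 are skipped. Para-bromination of the phenol (NBS, CH2Cl2, −40 → 0 °C; the phenol ring is more reactive than ring B and C1' is its only free para position) gives 4-bromo-2-[(1S,2S)-1-(tert-butyldimethylsilyloxy)-1-(3,4-dimethoxyphenyl)propan-2-yl]-6-methoxyphenol F11. Stille coupling with allyltributylstannane (Pd(PPh3)4, LiCl, DMF, 90 °C) then gives 21.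

**Further compounds**
F1 | step 6 | methyl (4S,5S)-5-(tert-butyldimethylsilyloxy)-5-(3,4-dimethoxyphenyl)-4-methylpent-2-ynoate | COC(=O)C#C[C@H](C)[C@H](O[Si](C)(C)C(C)(C)C)c1ccc(OC)c(OC)c1
F2 | step 6 | methyl 1-methoxy-3-[(1S,2S)-1-(tert-butyldimethylsilyloxy)-1-(3,4-dimethoxyphenyl)propan-2-yl]bicyclo[2.2.2]octa-2,5-diene-2-carboxylate (bridgeheads undefined) | COC(=O)C1=C([C@H](C)[C@H](O[Si](C)(C)C(C)(C)C)c2ccc(OC)c(OC)c2)C2C=CC1(OC)CC2
F3 | step 6 | methyl 2-[(1S,2S)-1-(tert-butyldimethylsilyloxy)-1-(3,4-dimethoxyphenyl)propan-2-yl]-6-methoxybenzoate | COC(=O)c1c(OC)cccc1[C@H](C)[C@H](O[Si](C)(C)C(C)(C)C)c1ccc(OC)c(OC)c1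
F4 | step 6 | {2-[(1S,2S)-1-(tert-butyldimethylsilyloxy)-1-(3,4-dimethoxyphenyl)propan-2-yl]-6-methoxyphenyl}methanol | OCc1c(OC)cccc1[C@H](C)[C@H](O[Si](C)(C)C(C)(C)C)c1ccc(OC)c(OC)c1
F5 | step 6 | 2-[(1S,2S)-1-(tert-butyldimethylsilyloxy)-1-(3,4-dimethoxyphenyl)propan-2-yl]-6-methoxybenzaldehyde | O=Cc1c(OC)cccc1[C@H](C)[C@H](O[Si](C)(C)C(C)(C)C)c1ccc(OC)c(OC)c1
F6 | step 6 | 2-[(1S,2S)-1-(tert-butyldimethylsilyloxy)-1-(3,4-dimethoxyphenyl)propan-2-yl]-6-methoxyphenyl formate | O=COc1c(OC)cccc1[C@H](C)[C@H](O[Si](C)(C)C(C)(C)C)c1ccc(OC)c(OC)c1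
F7 | step 2 | (E)-crotylbis(isopinocampheyl)borane, (+)-α-pinene series | C/C=C/CB([C@@H]1C[C@@H]2C[C@H]([C@H]1C)C2(C)C)[C@@H]1C[C@@H]2C[C@H]([C@H]1C)C2(C)C
F8 | step 2 | (1S,2S)-1-(3,4-dimethoxyphenyl)-2-methylbut-3-en-1-ol | C=C[C@H](C)[C@H](O)c1ccc(OC)c(OC)c1
F9 | step 2 | tert-butyl{[(1S,2S)-1-(3,4-dimethoxyphenyl)-2-methylbut-3-en-1-yl]oxy}dimethylsilane | C=C[C@H](C)[C@H](O[Si](C)(C)C(C)(C)C)c1ccc(OC)c(OC)c1
F10 | step 2 | (2R,3S)-3-(tert-butyldimethylsilyloxy)-3-(3,4-dimethoxyphenyl)-2-methylpropanal | O=C[C@H](C)[C@H](O[Si](C)(C)C(C)(C)C)c1ccc(OC)c(OC)c1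
F11 | step 9 | 4-bromo-2-[(1S,2S)-1-(tert-butyldimethylsilyloxy)-1-(3,4-dimethoxyphenyl)propan-2-yl]-6-methoxyphenol | COc1cc(Br)cc([C@H](C)[C@H](O[Si](C)(C)C(C)(C)C)c2ccc(OC)c(OC)c2)c1O
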